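**Strategy**

Everything rests on not cross-coupling the tetra-ortho-substituted C3–C6 biaryl bond between flavone 1 and the luteolin unit. The future luteolin ring A is first placed on C2 of a 2,2-diarylchroman-4-one and then moved to C3 by an oxidative 1,2-aryl shift that also aromatises ring C. This uses the fact that C3 of ring C adjoins C2, whose cation is stabilised by O1 and the 4-oxygenated phenyl ring, and that the migrating ring is bonded through a carbon flanked by two oxygens and para to the future luteolin O1, so its symmetry permits only the 6-linked flavone. The precursor is the trimethylsilyl enol ether 16 of that chromanone.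

Key step: step 10

Remark on the chemistry: the target structure defines no configuration for the four-fold ortho-substituted biaryl axis, so the axis is treated as unspecified and is not controlled.

**Route**

Step 1
Reactants: 1 2,4,6-trihydroxybenzaldehyde
Product: 2 2,6-dihydroxy-4-(triisopropylsilyloxy)benzaldehyde
Conditions: i-Pr3SiCl (1.05 eq), imidazole, DMF, 0 °C
Reagents that add atoms: triisopropylsilyl chloride, CC(C)[Si](Cl)(C(C)C)C(C)C
Why: Regioselective O-silylation; the 4-OH is para to the formyl group, the most acidic and the only hydroxyl not flanked by the CHO group, so one equivalent of the bulky silyl chloride should take it alone.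

Step 2
Reactants: 2 2,6-dihydroxy-4-(triisopropylsilyloxy)benzaldehyde
Product: 3 2,6-bis(benzyloxy)-4-(triisopropylsilyloxy)benzaldehyde
Conditions: BnOH, PPh3, DIAD, THF, 0 °C → rt
Reagents that add atoms: benzyl alcohol, OCc1ccccc1
Why: Double Mitsunobu etherification of the two acidic ortho-hydroxyls under neutral conditions, which spares the aryl silyl ether that a carbonate or hydroxide base could remove.

Step 3
Reactants: 3 2,6-bis(benzyloxy)-4-(triisopropylsilyloxy)benzaldehyde; 4 1-benzyloxy-4-bromobenzene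
Product: 6 racemic [2,6-bis(benzyloxy)-4-(triisopropylsilyloxy)phenyl](4-benzyloxyphenyl)methanol, via aryl Grignard reagent 5 (not isolated)
Conditions: Mg, THF, reflux (4 → 5); then 3, THF, 0 °C → rt
Reagents that add atoms: none
Why: Grignard addition to a non-enolisable aldehyde; the carbinol centre is formed racemic and is removed by the oxidation that follows.

Step 4
Reactants: 6 racemic [2,6-bis(benzyloxy)-4-(triisopropylsilyloxy)phenyl](4-benzyloxyphenyl)methanol
Product: 7 [2,6-bis(benzyloxy)-4-(triisopropylsilyloxy)phenyl](4-benzyloxyphenyl)methanone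
Conditions: MnO2, CH2Cl2, rt
Reagents that add atoms: none
Why: MnO2 oxidation of a doubly benzylic alcohol under neutral conditions, avoiding any acid that would ionise this very electron-rich carbinol.

Step 5
Reactants: 8 2-hydroxy-4,6-dimethoxybenzaldehyde
Product: 9 2,4-dimethoxy-6-(methoxymethoxy)benzaldehyde
Conditions: MOMCl, i-Pr2NEt, CH2Cl2, 0 °C → rt
Reagents that add atoms: chloromethyl methyl ether, COCCl
Why: O-alkylation of the chelated phenol to a methoxymethyl acetal that withstands the organolithium step and is later removed by acid without touching benzyl or methyl ethers.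

Step 6
Reactants: 9 2,4-dimethoxy-6-(methoxymethoxy)benzaldehyde
Product: 10 2-ethynyl-1,5-dimethoxy-3-(methoxymethoxy)benzene
Conditions: dimethyl (1-diazo-2-oxopropyl)phosphonate, K2CO3, MeOH, rt
Reagents that add atoms: dimethyl (1-diazo-2-oxopropyl)phosphonate, COP(=O)(OC)C(=[N+]=[N-])C(C)=O
Why: Ohira–Bestmann (Seyferth–Gilbert) homologation of a non-enolisable aldehyde to the terminal alkyne under mild carbonate conditions that the acetal and methyl ethers tolerate.

Step 7
Reactants: 10 2-ethynyl-1,5-dimethoxy-3-(methoxymethoxy)benzene; 7 [2,6-bis(benzyloxy)-4-(triisopropylsilyloxy)phenyl](4-benzyloxyphenyl)methanone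
Product: 12 racemic 1-[2,6-bis(benzyloxy)-4-(triisopropylsilyloxy)phenyl]-1-(4-benzyloxyphenyl)-3-[2,4-dimethoxy-6-(methoxymethoxy)phenyl]prop-2-yn-1-ol, via lithium acetylide 11 (not isolated)
Conditions: n-BuLi, THF, −78 °C; then 7, −78 °C → rt
Reagents that add atoms: none
Why: 1,2-addition of a slim lithium acetylide to a hindered diaryl ketone that has no α-hydrogen to lose; the tertiary carbinol centre is racemic and is erased in the next step.

Step 8
Reactants: 12 racemic 1-[2,6-bis(benzyloxy)-4-(triisopropylsilyloxy)phenyl]-1-(4-benzyloxyphenyl)-3-[2,4-dimethoxy-6-(methoxymethoxy)phenyl]prop-2-yn-1-ol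
Product: 15 racemic 2-(4-benzyloxyphenyl)-2-[2,6-bis(benzyloxy)-4-(triisopropylsilyloxy)phenyl]-5,7-dimethoxychroman-4-one, via MOM-protected enone 13 (not isolated), via phenol enone 14 (not isolated)
Conditions: TsOH·H2O (cat.), THF–H2O, rt; then HCl, MeOH, 45 °C
Reagents that add atoms: water, O
Why: Acid ionises the carbinol to a propargyl/allenyl cation that takes up water at the alkyne terminus (Meyer–Schuster rearrangement), methanolic HCl then cleaves the acetal, and the freed phenol closes ring C by 6-endo oxa-Michael addition onto the doubly benzylic β-carbon, giving a racemic C2 that later becomes sp2; the benzyl and aryl silyl ethers should survive dilute acid.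

Step 9
Reactants: 15 racemic 2-(4-benzyloxyphenyl)-2-[2,6-bis(benzyloxy)-4-(triisopropylsilyloxy)phenyl]-5,7-dimethoxychroman-4-one
Product: 16 racemic 2-(4-benzyloxyphenyl)-2-[2,6-bis(benzyloxy)-4-(triisopropylsilyloxy)phenyl]-5,7-dimethoxy-4-(trimethylsilyloxy)-2H-chromene
Conditions: Me3SiOTf, Et3N, CH2Cl2, 0 °C
Reagents that add atoms: trimethylsilyl trifluoromethanesulfonate, C[Si](C)(C)OS(=O)(=O)C(F)(F)F
Why: Soft enolisation of the aryl ketone gives the enol silane without a free enolate, which could open ring C by retro-oxa-Michael reaction.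

Step 10
Reactants: 16 racemic 2-(4-benzyloxyphenyl)-2-[2,6-bis(benzyloxy)-4-(triisopropylsilyloxy)phenyl]-5,7-dimethoxy-4-(trimethylsilyloxy)-2H-chromene
Product: 17 2-(4-benzyloxyphenyl)-3-[2,6-bis(benzyloxy)-4-(triisopropylsilyloxy)phenyl]-5,7-dimethoxychromen-4-one
Conditions: PhI(OAc)2 (1.05 eq), BF3·OEt2, MeCN–CH2Cl2, −40 °C → 0 °C
Reagents that add atoms: none
Why: Proposed new method: the enol silane, far more nucleophilic than any arene ring present, attacks the BF3-activated trivalent iodine reagent at C3 with loss of the silyl group to give a C3–I(Ph)OAc ketone; the 2,6-bis(benzyloxy)-4-silyloxyphenyl group on C2 then bridges to C3 as a phenonium ion while PhI departs, the C2 cation is held by O1 and the 4-benzyloxyphenyl ring, and loss of the C3 proton gives the chromone. The closest known reaction type is the oxidative 2,3-aryl migration of flavanones to isoflavones with PhI(OH)OTs in MeCN or with Tl(NO3)3 (trivalent thallium), together with the related 1,2-aryl shift of chalcones; the difference here is that C2 carries two aryl groups and no hydrogen. No ring is closed: the C3–aryl bond forms as the C2–aryl bond breaks, and ring C of flavone 1 is aromatised to the pyranone. No stereocentre is created, racemic C2 becomes sp2, and the new biaryl axis bears a symmetric ring at this stage. The step needs migration of the tri-oxygenated ring in preference to the 4-benzyloxyphenyl ring, to O1 and to the ring A carbon C4a (ring contraction): its two ortho and one para oxygen donors make it the best bridging group, the iodane should add to the face away from this bulkier aryl group and so place it anti to the leaving group, the shift relieves the crowded quaternary centre, and the absence of an alcohol solvent removes the hemiketal that ring contraction requires. Plain dehydrogenation cannot compete because C2 has no hydrogen, acetate capture at the neopentyl-like C3 should be slow, and low temperature with one equivalent of oxidant protects the free positions of the electron-rich rings.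

Step 11
Reactants: 17 2-(4-benzyloxyphenyl)-3-[2,6-bis(benzyloxy)-4-(triisopropylsilyloxy)phenyl]-5,7-dimethoxychromen-4-one
Product: 18 2-(4-benzyloxyphenyl)-3-[2,6-bis(benzyloxy)-4-hydroxyphenyl]-5,7-dimethoxychromen-4-one
Conditions: Bu4NF, AcOH, THF, 0 °C
Reagents that add atoms: none
Why: Fluoride-induced cleavage of the aryl silyl ether, orthogonal to the benzyl and methyl ethers, with acetic acid buffering so that the electron-rich phenoxide does not linger.

Step 12
Reactants: 18 2-(4-benzyloxyphenyl)-3-[2,6-bis(benzyloxy)-4-hydroxyphenyl]-5,7-dimethoxychromen-4-one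
Product: 19 3-[3-acetyl-2,6-bis(benzyloxy)-4-hydroxyphenyl]-2-(4-benzyloxyphenyl)-5,7-dimethoxychromen-4-one
Conditions: Ac2O, BF3·OEt2, CH2Cl2, 0 °C → rt; aq. NaOAc
Reagents that add atoms: acetic anhydride, CC(=O)OC(C)=O
Why: Friedel–Crafts C-acetylation (or O-acetylation followed by Fries shift), driven by the boron chelate of the ortho-hydroxy ketone, should occur only on the phenolic ring, whose two positions ortho to the OH are equivalent by symmetry, while both chromone-conjugated rings are deactivated.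

Step 13
Reactants: 20 3,4-bis(benzyloxy)benzoic acid
Product: 21 3,4-bis(benzyloxy)benzoyl chloride
Conditions: (COCl)2, DMF (cat.), CH2Cl2, 0 °C → rt
Reagents that add atoms: oxalyl chloride, O=C(Cl)C(=O)Cl
Why: Standard conversion of an acid to its chloride with oxalyl chloride under DMF (Vilsmeier-type) catalysis, the crude chloride being used directly.

Step 14
Reactants: 19 3-[3-acetyl-2,6-bis(benzyloxy)-4-hydroxyphenyl]-2-(4-benzyloxyphenyl)-5,7-dimethoxychromen-4-one; 21 3,4-bis(benzyloxy)benzoyl chloride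
Product: 23 1-[3,4-bis(benzyloxy)phenyl]-3-{2,4-bis(benzyloxy)-6-hydroxy-3-[2-(4-benzyloxyphenyl)-5,7-dimethoxy-4-oxochromen-3-yl]phenyl}propane-1,3-dione, via dilithium dianion 22 (not isolated)
Conditions: LiN(SiMe3)2 (3.2 eq), THF, −78 °C; then 21, −78 °C → 0 °C; aq. HCl
Reagents that add atoms: none
Why: Direct C-aroylation of the phenoxide–enolate dianion (a Baker–Venkataraman-type Claisen condensation), in which the chelated lithium phenoxide is a poor nucleophile and the third equivalent of base deprotonates the diketone as it forms.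

Step 15
Reactants: 23 1-[3,4-bis(benzyloxy)phenyl]-3-{2,4-bis(benzyloxy)-6-hydroxy-3-[2-(4-benzyloxyphenyl)-5,7-dimethoxy-4-oxochromen-3-yl]phenyl}propane-1,3-dione
Product: 24 5,7-bis(benzyloxy)-2-[3,4-bis(benzyloxy)phenyl]-6-[2-(4-benzyloxyphenyl)-5,7-dimethoxy-4-oxochromen-3-yl]chromen-4-one
Conditions: TsOH·H2O (cat.), toluene, 80 °C
Reagents that add atoms: none
Why: Acid-catalysed cyclodehydration of the ortho-hydroxyaryl 1,3-diketone closes the pyranone ring of flavone 2 (6-exo addition of the phenol to the aroyl carbonyl, then loss of water) onto the only free phenol, so only the 6-linked isomer can form.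

Step 16
Reactants: 24 5,7-bis(benzyloxy)-2-[3,4-bis(benzyloxy)phenyl]-6-[2-(4-benzyloxyphenyl)-5,7-dimethoxy-4-oxochromen-3-yl]chromen-4-one
Product: 26 2-(3,4-dihydroxyphenyl)-5,7-dihydroxy-6-[5-hydroxy-2-(4-hydroxyphenyl)-7-methoxy-4-oxochromen-3-yl]chromen-4-one (target CNP0200311.0), via pentaphenol 25 (not isolated)
Conditions: BCl3 (excess), C6HMe5, CH2Cl2, −78 °C → rt; MeOH
Reagents that add atoms: none
Why: BCl3 with pentamethylbenzene as benzyl-cation scavenger cleaves the five aryl benzyl ethers at low temperature, and on warming the same Lewis acid, chelated between C4=O and the peri 5-OMe of flavone 1, cleaves only that methyl ether (chelation-controlled demethylation), leaving the non-chelated 7-OMe.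

**Compound list**

1 | 2,4,6-trihydroxybenzaldehyde | O=Cc1c(O)cc(O)cc1O | starting material
2 | 2,6-dihydroxy-4-(triisopropylsilyloxy)benzaldehyde | O=Cc1c(O)cc(O[Si](C(C)C)(C(C)C)C(C)C)cc1O | intermediate
3 | 2,6-bis(benzyloxy)-4-(triisopropylsilyloxy)benzaldehyde | O=Cc1c(OCc2ccccc2)cc(O[Si](C(C)C)(C(C)C)C(C)C)cc1OCc1ccccc1 | intermediate
4 | 1-benzyloxy-4-bromobenzene | Brc1ccc(OCc2ccccc2)cc1 | starting material
5 | (4-benzyloxyphenyl)magnesium bromide | Br[Mg]c1ccc(OCc2ccccc2)cc1 | intermediate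
6 | racemic [2,6-bis(benzyloxy)-4-(triisopropylsilyloxy)phenyl](4-benzyloxyphenyl)methanol | OC(c1ccc(OCc2ccccc2)cc1)c1c(OCc2ccccc2)cc(O[Si](C(C)C)(C(C)C)C(C)C)cc1OCc1ccccc1 | intermediate
7 | [2,6-bis(benzyloxy)-4-(triisopropylsilyloxy)phenyl](4-benzyloxyphenyl)methanone | O=C(c1ccc(OCc2ccccc2)cc1)c1c(OCc2ccccc2)cc(O[Si](C(C)C)(C(C)C)C(C)C)cc1OCc1ccccc1 | intermediate
8 | 2-hydroxy-4,6-dimethoxybenzaldehyde | O=Cc1c(O)cc(OC)cc1OC | starting material
9 | 2,4-dimethoxy-6-(methoxymethoxy)benzaldehyde | O=Cc1c(OCOC)cc(OC)cc1OC | intermediate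
10 | 2-ethynyl-1,5-dimethoxy-3-(methoxymethoxy)benzene | C#Cc1c(OCOC)cc(OC)cc1OC | intermediate
11 | lithium acetylide of 10 | [Li]C#Cc1c(OCOC)cc(OC)cc1OC | intermediate
12 | racemic 1-[2,6-bis(benzyloxy)-4-(triisopropylsilyloxy)phenyl]-1-(4-benzyloxyphenyl)-3-[2,4-dimethoxy-6-(methoxymethoxy)phenyl]prop-2-yn-1-ol | OC(C#Cc1c(OCOC)cc(OC)cc1OC)(c1ccc(OCc2ccccc2)cc1)c1c(OCc2ccccc2)cc(O[Si](C(C)C)(C(C)C)C(C)C)cc1OCc1ccccc1 | intermediate
13 | 3-[2,6-bis(benzyloxy)-4-(triisopropylsilyloxy)phenyl]-3-(4-benzyloxyphenyl)-1-[2,4-dimethoxy-6-(methoxymethoxy)phenyl]prop-2-en-1-one (double-bond geometry not defined) | O=C(C=C(c1ccc(OCc2ccccc2)cc1)c1c(OCc2ccccc2)cc(O[Si](C(C)C)(C(C)C)C(C)C)cc1OCc1ccccc1)c1c(OCOC)cc(OC)cc1OC | intermediate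
14 | 3-[2,6-bis(benzyloxy)-4-(triisopropylsilyloxy)phenyl]-3-(4-benzyloxyphenyl)-1-(2-hydroxy-4,6-dimethoxyphenyl)prop-2-en-1-one (double-bond geometry not defined) | O=C(C=C(c1ccc(OCc2ccccc2)cc1)c1c(OCc2ccccc2)cc(O[Si](C(C)C)(C(C)C)C(C)C)cc1OCc1ccccc1)c1c(O)cc(OC)cc1OC | intermediate
15 | racemic 2-(4-benzyloxyphenyl)-2-[2,6-bis(benzyloxy)-4-(triisopropylsilyloxy)phenyl]-5,7-dimethoxychroman-4-one | COc1cc(OC)c2c(c1)OC(c1ccc(OCc3ccccc3)cc1)(c1c(OCc3ccccc3)cc(O[Si](C(C)C)(C(C)C)C(C)C)cc1OCc1ccccc1)CC2=O | intermediate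
16 | racemic 2-(4-benzyloxyphenyl)-2-[2,6-bis(benzyloxy)-4-(triisopropylsilyloxy)phenyl]-5,7-dimethoxy-4-(trimethylsilyloxy)-2H-chromene | COc1cc(OC)c2c(c1)OC(c1ccc(OCc3ccccc3)cc1)(c1c(OCc3ccccc3)cc(O[Si](C(C)C)(C(C)C)C(C)C)cc1OCc1ccccc1)C=C2O[Si](C)(C)C | intermediate
17 | 2-(4-benzyloxyphenyl)-3-[2,6-bis(benzyloxy)-4-(triisopropylsilyloxy)phenyl]-5,7-dimethoxychromen-4-one | COc1cc(OC)c2c(=O)c(-c3c(OCc4ccccc4)cc(O[Si](C(C)C)(C(C)C)C(C)C)cc3OCc3ccccc3)c(-c3ccc(OCc4ccccc4)cc3)oc2c1 | intermediate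
18 | 2-(4-benzyloxyphenyl)-3-[2,6-bis(benzyloxy)-4-hydroxyphenyl]-5,7-dimethoxychromen-4-one | COc1cc(OC)c2c(=O)c(-c3c(OCc4ccccc4)cc(O)cc3OCc3ccccc3)c(-c3ccc(OCc4ccccc4)cc3)oc2c1 | intermediate
19 | 3-[3-acetyl-2,6-bis(benzyloxy)-4-hydroxyphenyl]-2-(4-benzyloxyphenyl)-5,7-dimethoxychromen-4-one | COc1cc(OC)c2c(=O)c(-c3c(OCc4ccccc4)cc(O)c(C(C)=O)c3OCc3ccccc3)c(-c3ccc(OCc4ccccc4)cc3)oc2c1 | intermediate
20 | 3,4-bis(benzyloxy)benzoic acid | OC(=O)c1ccc(OCc2ccccc2)c(OCc2ccccc2)c1 | starting material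
21 | 3,4-bis(benzyloxy)benzoyl chloride | ClC(=O)c1ccc(OCc2ccccc2)c(OCc2ccccc2)c1 | intermediate
22 | dilithium phenoxide–enolate of 19 | COc1cc(OC)c2c(=O)c(-c3c(OCc4ccccc4)cc(O[Li])c(C(=C)O[Li])c3OCc3ccccc3)c(-c3ccc(OCc4ccccc4)cc3)oc2c1 | intermediate
23 | 1-[3,4-bis(benzyloxy)phenyl]-3-{2,4-bis(benzyloxy)-6-hydroxy-3-[2-(4-benzyloxyphenyl)-5,7-dimethoxy-4-oxochromen-3-yl]phenyl}propane-1,3-dione | COc1cc(OC)c2c(=O)c(-c3c(OCc4ccccc4)cc(O)c(C(=O)CC(=O)c4ccc(OCc5ccccc5)c(OCc5ccccc5)c4)c3OCc3ccccc3)c(-c3ccc(OCc4ccccc4)cc3)oc2c1 | intermediate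
24 | 5,7-bis(benzyloxy)-2-[3,4-bis(benzyloxy)phenyl]-6-[2-(4-benzyloxyphenyl)-5,7-dimethoxy-4-oxochromen-3-yl]chromen-4-one | COc1cc(OC)c2c(=O)c(-c3c(OCc4ccccc4)cc4oc(-c5ccc(OCc6ccccc6)c(OCc6ccccc6)c5)cc(=O)c4c3OCc3ccccc3)c(-c3ccc(OCc4ccccc4)cc3)oc2c1 | intermediate
25 | 2-(3,4-dihydroxyphenyl)-5,7-dihydroxy-6-[2-(4-hydroxyphenyl)-5,7-dimethoxy-4-oxochromen-3-yl]chromen-4-one | COc1cc(OC)c2c(=O)c(-c3c(O)cc4oc(-c5ccc(O)c(O)c5)cc(=O)c4c3O)c(-c3ccc(O)cc3)oc2c1 | intermediate
26 | 2-(3,4-dihydroxyphenyl)-5,7-dihydroxy-6-[5-hydroxy-2-(4-hydroxyphenyl)-7-methoxy-4-oxochromen-3-yl]chromen-4-one (CNP0200311.0) | COc1cc(O)c2c(=O)c(-c3c(O)cc4oc(-c5ccc(O)c(O)c5)cc(=O)c4c3O)c(-c3ccc(O)cc3)oc2c1 | target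

**Step count**

Total steps: 16. Longest linear sequence: 13 steps (from 1 through steps 1–4, 7–12 and 14–16).

**Steps most likely to fail**

Step 10 (new method). The C3 iodane may be diverted before the aryl shift: capture by acetate at C3, migration of the 4-benzyloxyphenyl group or of O1, or attack of the oxidant on the electron-rich rings. The fallback uses known chemistry only, doing the aryl shift at the chalcone stage and adding the 2-aryl group afterwards. It sets out from aldehyde 3 and lithium acetylide 11 and returns to the route at 17.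
- Acetylide 11 would be added to 3 to give racemic 1-[2,6-bis(benzyloxy)-4-(triisopropylsilyloxy)phenyl]-3-[2,4-dimethoxy-6-(methoxymethoxy)phenyl]prop-2-yn-1-ol F1.
- Meyer–Schuster rearrangement (TsOH·H2O, wet THF) would give (E)-3-[2,6-bis(benzyloxy)-4-(triisopropylsilyloxy)phenyl]-1-[2,4-dimethoxy-6-(methoxymethoxy)phenyl]prop-2-en-1-one F2.
- Oxidative 1,2-aryl shift with Tl(NO3)3·3H2O (trivalent thallium) in MeOH–HC(OMe)3, as established for 2'-protected chalcones, would give racemic 2-[2,6-bis(benzyloxy)-4-(triisopropylsilyloxy)phenyl]-3,3-dimethoxy-1-[2,4-dimethoxy-6-(methoxymethoxy)phenyl]propan-1-one F3.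
- HCl in MeOH would remove the acetal protecting group and close the ring to 3-[2,6-bis(benzyloxy)-4-(triisopropylsilyloxy)phenyl]-5,7-dimethoxychromen-4-one F4.
- Copper-catalysed conjugate addition of Grignard reagent 5 at C2 (CuBr·SMe2, Me3SiCl, THF) would give racemic 2-(4-benzyloxyphenyl)-3-[2,6-bis(benzyloxy)-4-(triisopropylsilyloxy)phenyl]-5,7-dimethoxy-4-(trimethylsilyloxy)-2H-chromene F5.
- Dehydrogenation of this enol silane with DDQ would deliver 17.

Step 8. The very stabilised tertiary cation may lose benzyl or silyl groups, or be trapped by a neighbouring ring, before the 1,3-oxygen shift is complete. The fallback forms no carbocation: the 4-benzyloxyphenyl group enters by conjugate addition to an ynone. It sets out from aldehyde 3 and returns at enone 13, which then goes through the methanolic HCl stage of step 8.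
- Aldehyde 3 would be homologated (Me3SiCHN2, LiN(i-Pr)2, THF, −78 °C, Colvin rearrangement) to 1,3-bis(benzyloxy)-2-ethynyl-5-(triisopropylsilyloxy)benzene F6.
- n-BuLi would convert it into the lithium acetylide of 1,3-bis(benzyloxy)-2-ethynyl-5-(triisopropylsilyloxy)benzene F7.
- Addition to aldehyde 9 would give racemic 3-[2,6-bis(benzyloxy)-4-(triisopropylsilyloxy)phenyl]-1-[2,4-dimethoxy-6-(methoxymethoxy)phenyl]prop-2-yn-1-ol F8.
- MnO2 would oxidise it to 3-[2,6-bis(benzyloxy)-4-(triisopropylsilyloxy)phenyl]-1-[2,4-dimethoxy-6-(methoxymethoxy)phenyl]prop-2-yn-1-one F9.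
- Copper-catalysed conjugate addition of Grignard reagent 5 (CuBr·SMe2, THF, −40 °C) would give 13.

If instead the closure onto the crowded quaternary C2 is itself unfavourable, the fallback of step 10 applies, since it never passes through a 2,2-diarylchromanone.

Step 12. The Lewis acid may cleave the benzyl ether beside the new acetyl group, which would destroy the oxygen differentiation that step 15 relies on, or acetylation may stop at oxygen. The fallback replaces electrophilic acylation by halogenation and cross-coupling. It sets out from phenol 18 and returns at 19.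
- NIS (1 eq, CH2Cl2–MeCN, −20 °C) would iodinate ortho to the hydroxyl to give 2-(4-benzyloxyphenyl)-3-[2,6-bis(benzyloxy)-4-hydroxy-3-iodophenyl]-5,7-dimethoxychromen-4-one F10.
- Stille coupling with tributyl(1-ethoxyvinyl)stannane and Pd(PPh3)4 (zerovalent palladium) in toluene at 90 °C would give 2-(4-benzyloxyphenyl)-3-[2,6-bis(benzyloxy)-3-(1-ethoxyvinyl)-4-hydroxyphenyl]-5,7-dimethoxychromen-4-one F11.
- Dilute HCl in THF would hydrolyse the enol ether to 19.

**Further compounds**

F1 | step 10 | racemic 1-[2,6-bis(benzyloxy)-4-(triisopropylsilyloxy)phenyl]-3-[2,4-dimethoxy-6-(methoxymethoxy)phenyl]prop-2-yn-1-ol | OC(C#Cc1c(OCOC)cc(OC)cc1OC)c1c(OCc2ccccc2)cc(O[Si](C(C)C)(C(C)C)C(C)C)cc1OCc1ccccc1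
F2 | step 10 | (E)-3-[2,6-bis(benzyloxy)-4-(triisopropylsilyloxy)phenyl]-1-[2,4-dimethoxy-6-(methoxymethoxy)phenyl]prop-2-en-1-one | COCOc1cc(OC)cc(OC)c1C(=O)/C=C/c1c(OCc2ccccc2)cc(O[Si](C(C)C)(C(C)C)C(C)C)cc1OCc1ccccc1
F3 | step 10 | racemic 2-[2,6-bis(benzyloxy)-4-(triisopropylsilyloxy)phenyl]-3,3-dimethoxy-1-[2,4-dimethoxy-6-(methoxymethoxy)phenyl]propan-1-one | COCOc1cc(OC)cc(OC)c1C(=O)C(C(OC)OC)c1c(OCc2ccccc2)cc(O[Si](C(C)C)(C(C)C)C(C)C)cc1OCc1ccccc1
F4 | step 10 | 3-[2,6-bis(benzyloxy)-4-(triisopropylsilyloxy)phenyl]-5,7-dimethoxychromen-4-one | COc1cc(OC)c2c(=O)c(-c3c(OCc4ccccc4)cc(O[Si](C(C)C)(C(C)C)C(C)C)cc3OCc3ccccc3)coc2c1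
F5 | step 10 | racemic 2-(4-benzyloxyphenyl)-3-[2,6-bis(benzyloxy)-4-(triisopropylsilyloxy)phenyl]-5,7-dimethoxy-4-(trimethylsilyloxy)-2H-chromene | COc1cc(OC)c2c(c1)OC(c1ccc(OCc3ccccc3)cc1)C(c1c(OCc3ccccc3)cc(O[Si](C(C)C)(C(C)C)C(C)C)cc1OCc1ccccc1)=C2O[Si](C)(C)C
F6 | step 8 | 1,3-bis(benzyloxy)-2-ethynyl-5-(triisopropylsilyloxy)benzene | C#Cc1c(OCc2ccccc2)cc(O[Si](C(C)C)(C(C)C)C(C)C)cc1OCc1ccccc1
F7 | step 8 | lithium acetylide of 1,3-bis(benzyloxy)-2-ethynyl-5-(triisopropylsilyloxy)benzene | [Li]C#Cc1c(OCc2ccccc2)cc(O[Si](C(C)C)(C(C)C)C(C)C)cc1OCc1ccccc1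
F8 | step 8 | racemic 3-[2,6-bis(benzyloxy)-4-(triisopropylsilyloxy)phenyl]-1-[2,4-dimethoxy-6-(methoxymethoxy)phenyl]prop-2-yn-1-ol | OC(C#Cc1c(OCc2ccccc2)cc(O[Si](C(C)C)(C(C)C)C(C)C)cc1OCc1ccccc1)c1c(OCOC)cc(OC)cc1OC
F9 | step 8 | 3-[2,6-bis(benzyloxy)-4-(triisopropylsilyloxy)phenyl]-1-[2,4-dimethoxy-6-(methoxymethoxy)phenyl]prop-2-yn-1-one | O=C(C#Cc1c(OCc2ccccc2)cc(O[Si](C(C)C)(C(C)C)C(C)C)cc1OCc1ccccc1)c1c(OCOC)cc(OC)cc1OC
F10 | step 12 | 2-(4-benzyloxyphenyl)-3-[2,6-bis(benzyloxy)-4-hydroxy-3-iodophenyl]-5,7-dimethoxychromen-4-one | COc1cc(OC)c2c(=O)c(-c3c(OCc4ccccc4)cc(O)c(I)c3OCc3ccccc3)c(-c3ccc(OCc4ccccc4)cc3)oc2c1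
F11 | step 12 | 2-(4-benzyloxyphenyl)-3-[2,6-bis(benzyloxy)-3-(1-ethoxyvinyl)-4-hydroxyphenyl]-5,7-dimethoxychromen-4-one | COc1cc(OC)c2c(=O)c(-c3c(OCc4ccccc4)cc(O)c(C(=C)OCC)c3OCc3ccccc3)c(-c3ccc(OCc4ccccc4)cc3)oc2c1
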